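The runs stem from a simulated flask on assumed constants.

I start with an easy count of who can meet whom, and I carry one rule from it: as long as free nucleophile and acid set free stay small, each target costs two free base.

in all of them: electrophile 20 mM

|  | free base | protonated nucleophile | protic impurity | remark | time |
|---|---|---|---|---|---|
| ochre | 11 mM | 16 mM | 6 mM | run made earlier |  |
| grey | 52 mM | 16 mM | 6 mM | run made earlier |  |
| north-west | 64.0 mM | 16.0 mM | 6.00 mM |  | 5.0 h |
| south | 32.0 mM | 16.0 mM | 6.00 mM |  | 5.0 h |
| east | 16.0 mM | 16.0 mM | 6.00 mM |  | 5.0 h |

| run | time / h | electrophile / % | target / % |
|---|---|---|---|
| ochre | 0.200 | 94 | 4 |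
| ochre | 0.417 | 82 | 5 |
| ochre | 0.667 | 78 | 7 |
| ochre | 1.33 | 67 | 11 |
| ochre | 2.50 | 57 | 18 |
| grey | 0.200 | 91 | 7 |
| grey | 0.667 | 71 | 11 |
| grey | 1.33 | 54 | 21 |
| grey | 2.00 | 42 | 33 |
| grey | 2.50 | 39 | 36 |

(each reading ± 1.5 percentage points)

- part of the electrophile that has reacted at the end, north-west
- part of the electrophile that has reacted at the end, south
- part of the electrophile that has reacted at the end, east
- what raising the concentration of free base from its lowest to its highest value here does to the part of the electrophile that has reacted (changes below 5 percentage points count as none) (it rises / no change / it falls)

1. The main step alone. Electrophile meets nucleophile, and the nucleophile is charged as protonated nucleophile, 16.0 mM against 20 mM of electrophile. That is less, so protonated nucleophile is the limiting reagent, and target can reach 80.0% of the electrophile.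

2. Add the acid steps. I take the binding of acid set free to nucleophile as fast, so that free nucleophile and free acid stay small beside the other amounts. Then each target takes two free base: one removes the acid from a protonated nucleophile, and one takes up the acid that the main step sets free. I call the base bill the free base charged over twice the electrophile charged, the share of electrophile whose target that charge pays for at two free base each: 40.0% in east, 80.0% in south, 160% in north-west. East's bill is smaller than the nucleophile share, so free base is the charge I watch there. The readings at 2.50 h have target paying with 65.5% of the free base in ochre, but 27.7% in grey.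

3. Add the impurity. Electrophile lost without becoming target reads 25.0% in ochre and 25.0% in grey. The protic impurity charge is 30.0% of the electrophile, and the step that takes it uses no free base.

4. The forecast, made from the same runs, gives 76% (68% to 85%) for north-west, 67% (60% to 75%) for south and 56% (49% to 63%) for east. For the part reacted, as free base goes from lowest to highest, its answer is: it rises, in its own words “Conversion therefore rises with base”.

    electrophile + nucleophile → acid set free + target (k = 3.00 M⁻¹ min⁻¹)
    nucleophile + acid set free ⇌ protonated nucleophile, settled at all times (K = 1.10 × 10⁵ M⁻¹)
    acid set free + free base ⇌ salt of the base (K = 3.90 × 10⁵ M⁻¹, k = 35.0 M⁻¹ min⁻¹)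
    electrophile + protic impurity → quenched substrate (k = 0.990 M⁻¹ min⁻¹)

The flasks give 83.5% in north-west, 73.4% in south and 61.4% in east, and for the part reacted, as free base goes from lowest to highest, the answer is: it rises, by 22 percentage points. At 5.00 h east holds 13.2 mM of salt of the base against 6.49 mM of target, 2.03 per target, and its target stands at 81.1% of its bill. A further flask, like south but with 50 mM of electrophile, has a bill of 32.0%. It ends with target at 26.1%, which at two free base each comes to 26.1 mM, and its salt of the base stands at 26.1 mM.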